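**Plan**

- Numbering: chroman positions O1 to C8a, side chain C1' to C13' outward from C2. The retrosynthesis cuts, in order, the aryl O–Si bond, C2'–C3', then O1–C2 together with C1'–C2' (one palladium domino), then the aryl–C4 bond; the C14 chain piece is cut at C5'–C6'.
- Forward: methylhydroquinone is silylated, iodinated and given a 3-methylbut-3-enyl arm. The dihydropyran ring then closes with uptake of CO and methanol to give the C2 acetate. Reduction, tosylation and a copper-catalysed Grignard coupling attach C3'–C13', and fluoride frees the phenol.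
- Enabling feature: C2 of the dihydropyran ring is a fully substituted ether carbon (O1, CH3, C3, C1'), so palladium on C1' has no β-hydrogen and is trapped by carbon monoxide instead of eliminating.
- Stereochemistry: C2 comes from the chiral bis(oxazolinyl)binaphthyl ligand on palladium (enantioface choice of the alkene), C4' from (S)-3-bromo-2-methylpropan-1-ol, C8' from (R)-citronellol. None of the three is at a reacting carbon afterwards.

Key step: step 4

Assumption: the (S,S)-benzyl ligand, (S)-2,2'-bis[(4S)-4-benzyl-4,5-dihydrooxazol-2-yl]-1,1'-binaphthyl ((S,S)-Bn-BOXAX), is expected to give the 2S ester by analogy with closely related phenols; if the sense proves opposite, its enantiomer is used.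

**Route**

Step 1
Reactants: 1 methylhydroquinone
Product: 2 4-[tert-butyl(dimethyl)silyl]oxy-2-methylphenol
Conditions: TBSCl (1.0 equiv), imidazole (2.2 equiv), DMF, −10 °C → 0 °C
Reagents that add atoms: tert-butyl(chloro)dimethylsilane (TBSCl), CC(C)(C)[Si](C)(C)Cl
Why: Silyl ether formation with a bulky chlorosilane should be faster at the C4 hydroxyl, which has two ortho hydrogens, than at the C1 hydroxyl next to the methyl, so one equivalent at low temperature should favour the 4-O-silyl ether, with the regioisomer and the bis-ether removed by chromatography.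

Step 2
Reactants: 2 4-[tert-butyl(dimethyl)silyl]oxy-2-methylphenol
Product: 3 4-[tert-butyl(dimethyl)silyl]oxy-2-iodo-6-methylphenol
Conditions: I2 (1.05 equiv), morpholine (3 equiv), CH2Cl2, 0 °C → 20 °C, dark
Reagents that add atoms: iodine, [I][I]
Why: Electrophilic aromatic iodination with the iodine–morpholine complex acts on the hydrogen-bonded, phenoxide-like phenol and so should substitute ortho to the free hydroxyl; the para position is blocked, the other ortho position carries the methyl, and the positions flanking the bulky silyl ether are less activated.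

Step 3
Reactants: 3 4-[tert-butyl(dimethyl)silyl]oxy-2-iodo-6-methylphenol; 4 4-bromo-2-methylbut-1-ene
Product: 6 4-[tert-butyl(dimethyl)silyl]oxy-2-methyl-6-(3-methylbut-3-enyl)phenol, via 3-methylbut-3-enylzinc bromide 5 (not isolated)
Conditions: 4 (1.5 equiv), Zn dust (activated with BrCH2CH2Br and Me3SiCl), LiCl, THF, 40 °C; then 3, Pd(OAc)2 (2 mol %), SPhos (4 mol %), THF, 25 °C
Reagents that add atoms: none
Why: Negishi cross-coupling, in which zinc inserts into the primary bromide, the aryl iodide adds to zerovalent palladium, and with the bulky biarylphosphine the aryl–alkyl reductive elimination should outrun β-hydride elimination, while the alkylzinc halide is protonated only slowly by the phenol and the excess covers losses.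

Step 4
Reactants: 6 4-[tert-butyl(dimethyl)silyl]oxy-2-methyl-6-(3-methylbut-3-enyl)phenol; 7 carbon monoxide; 8 methanol
Product: 9 methyl 2-[(2S)-6-[tert-butyl(dimethyl)silyl]oxy-2,8-dimethyl-3,4-dihydro-2H-chromen-2-yl]acetate
Conditions: Pd(OCOCF3)2 (5 mol %), (S,S)-Bn-BOXAX (20 mol %), p-benzoquinone (4 equiv), CO (1 atm), MeOH, 25 °C
Reagents that add atoms: none
Why: Divalent palladium carrying the chiral bis(oxazoline) binds the 1,1-disubstituted alkene of 6 and the phenol oxygen adds to its internal carbon (oxypalladation), forming O1–C2; because C2 then bears O1, methyl, C3 and C1', the C1' alkylpalladium has no β-hydrogen, so it inserts CO and the acylpalladium is cleaved by methanol (C1'–C2' and the ester), after which p-benzoquinone returns zerovalent palladium to the divalent state. The closest known reaction type is the enantioselective palladium-catalysed Wacker cyclization–carbonylation of 2-(3-methylbut-3-enyl)phenols to methyl 2-methylchroman-2-ylacetates. The dihydropyran ring closes in the 6-exo-trig mode. The C2 stereocentre is set under catalyst control: the C2-symmetric ligand differentiates the two alkene faces in the oxypalladation, and its enantiomer is chosen to give the 2S ester, which has the spatial arrangement of 2R in the target. The step needs attack at the internal alkene carbon, carbonylation ahead of protodepalladation and survival of the aryl silyl ether; the geminal disubstitution of the only alkene, the absence of β-hydrogens, the CO atmosphere and the nearly neutral medium should secure these.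

Step 5
Reactants: 9 methyl 2-[(2S)-6-[tert-butyl(dimethyl)silyl]oxy-2,8-dimethyl-3,4-dihydro-2H-chromen-2-yl]acetate
Product: 10 2-[(2S)-6-[tert-butyl(dimethyl)silyl]oxy-2,8-dimethyl-3,4-dihydro-2H-chromen-2-yl]ethanol
Conditions: DIBAL-H (2.5 equiv), CH2Cl2, −78 °C → 0 °C; aqueous potassium sodium tartrate work-up
Reagents that add atoms: none
Why: Ester reduction by two hydride transfers from the aluminium hydride at low temperature should give the primary alcohol without touching the aryl silyl ether or the non-enolisable quaternary C2.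

Step 6
Reactants: 10 2-[(2S)-6-[tert-butyl(dimethyl)silyl]oxy-2,8-dimethyl-3,4-dihydro-2H-chromen-2-yl]ethanol
Product: 11 2-[(2S)-6-[tert-butyl(dimethyl)silyl]oxy-2,8-dimethyl-3,4-dihydro-2H-chromen-2-yl]ethyl 4-methylbenzenesulfonate
Conditions: TsCl (1.3 equiv), Et3N (2 equiv), DMAP (0.1 equiv), CH2Cl2, 0 °C → 20 °C
Reagents that add atoms: 4-methylbenzenesulfonyl chloride (TsCl), Cc1ccc(cc1)S(=O)(=O)Cl
Why: DMAP-catalysed sulfonylation of the only free hydroxyl, a primary alcohol, is routine and leaves all other groups untouched.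

Step 7
Reactants: 12 (R)-citronellol
Product: 13 [(3R)-3,7-dimethyloct-6-enyl] 4-methylbenzenesulfonate
Conditions: TsCl (1.2 equiv), Et3N (2 equiv), DMAP (0.1 equiv), CH2Cl2, 0 °C → 20 °C
Reagents that add atoms: 4-methylbenzenesulfonyl chloride (TsCl), Cc1ccc(cc1)S(=O)(=O)Cl
Why: Sulfonylation of the primary alcohol under non-acidic conditions leaves the trisubstituted alkene and the C3 stereocentre unchanged.

Step 8
Reactants: 14 (2S)-3-bromo-2-methylpropan-1-ol
Product: 15 [(2S)-3-bromo-2-methylpropoxy]-tert-butyl-dimethylsilane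
Conditions: TBSCl (1.1 equiv), imidazole (1.5 equiv), CH2Cl2, 0 °C → 20 °C
Reagents that add atoms: tert-butyl(chloro)dimethylsilane (TBSCl), CC(C)(C)[Si](C)(C)Cl
Why: Silylation of the primary alcohol is fast under imidazole catalysis, and the β-branched primary bromide is inert to imidazole at this temperature.

Step 9
Reactants: 15 [(2S)-3-bromo-2-methylpropoxy]-tert-butyl-dimethylsilane; 13 [(3R)-3,7-dimethyloct-6-enyl] 4-methylbenzenesulfonate
Product: 17 tert-butyl-dimethyl-[(2R,6S)-2,6,10-trimethylundec-9-enoxy]silane, via 3-silyloxy-2-methylpropylmagnesium bromide 16 (not isolated)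
Conditions: 15 (1.4 equiv), Mg turnings (BrCH2CH2Br initiation), THF, 40 °C; then 13, Li2CuCl4 (3 mol %), THF, −78 °C → 20 °C
Reagents that add atoms: none
Why: Magnesium insertion gives a γ-silyloxy Grignard reagent that has no β-leaving group, and the copper-catalysed Grignard–tosylate coupling forms C5'–C6' by SN2 displacement at an unbranched primary carbon, with neither stereocentre at a reacting carbon (the descriptor at the methyl-bearing carbon changes from S to R only through the priority rules).

Step 10
Reactants: 17 tert-butyl-dimethyl-[(2R,6S)-2,6,10-trimethylundec-9-enoxy]silane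
Product: 18 (2R,6S)-2,6,10-trimethylundec-9-en-1-ol
Conditions: Bu4NF (1.2 equiv), THF, 20 °C
Reagents that add atoms: none
Why: Fluoride-induced desilylation, driven by the strength of the Si–F bond, frees the primary alcohol without affecting the alkene.

Step 11
Reactants: 18 (2R,6S)-2,6,10-trimethylundec-9-en-1-ol
Product: 19 (6S,10R)-11-bromo-2,6,10-trimethylundec-2-ene
Conditions: CBr4 (1.2 equiv), PPh3 (1.25 equiv), CH2Cl2, 0 °C
Reagents that add atoms: tetrabromomethane, BrC(Br)(Br)Br
Why: Appel reaction, in which bromide displaces the alkoxyphosphonium group at the primary carbon under neutral conditions, so the adjacent stereocentre and the trisubstituted alkene are not affected.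

Step 12
Reactants: 19 (6S,10R)-11-bromo-2,6,10-trimethylundec-2-ene; 11 2-[(2S)-6-[tert-butyl(dimethyl)silyl]oxy-2,8-dimethyl-3,4-dihydro-2H-chromen-2-yl]ethyl 4-methylbenzenesulfonate
Product: 21 tert-butyl-[[(2R)-2,8-dimethyl-2-[(4R,8S)-4,8,12-trimethyltridec-11-enyl]-3,4-dihydro-2H-chromen-6-yl]oxy]-dimethylsilane, via 2,6,10-trimethylundec-9-enylmagnesium bromide 20 (not isolated)
Conditions: 19 (1.5 equiv), Mg turnings, THF, 50 °C; then 11, Li2CuCl4 (5 mol %), THF, −78 °C → 20 °C
Reagents that add atoms: none
Why: Copper-catalysed sp3–sp3 coupling of the primary Grignard reagent with the primary tosylate forms C2'–C3', the aryl silyl ether is inert to the Grignard reagent at low temperature, and C2, C4' and C8' are not at reacting carbons, so all three configurations are carried into the product (C2 becomes R only by the priority rules).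

Step 13
Reactants: 21 tert-butyl-[[(2R)-2,8-dimethyl-2-[(4R,8S)-4,8,12-trimethyltridec-11-enyl]-3,4-dihydro-2H-chromen-6-yl]oxy]-dimethylsilane
Product: 22 (2R)-2,8-dimethyl-2-[(4R,8S)-4,8,12-trimethyltridec-11-enyl]-3,4-dihydro-2H-chromen-6-ol
Conditions: Bu4NF (1.1 equiv), AcOH (1.1 equiv), THF, 0 °C, argon
Reagents that add atoms: none
Why: Buffered fluoride cleaves the aryl silyl ether quickly and mildly, and the acetic acid and inert atmosphere keep the electron-rich phenol from oxidising as its phenoxide.

**Compound list**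

1 | methylhydroquinone (2-methylbenzene-1,4-diol) | Cc1cc(O)ccc1O | starting material
2 | 4-[tert-butyl(dimethyl)silyl]oxy-2-methylphenol | Cc1cc(O[Si](C)(C)C(C)(C)C)ccc1O | intermediate
3 | 4-[tert-butyl(dimethyl)silyl]oxy-2-iodo-6-methylphenol | Cc1cc(O[Si](C)(C)C(C)(C)C)cc(I)c1O | intermediate
4 | 4-bromo-2-methylbut-1-ene | CC(=C)CCBr | starting material
5 | 3-methylbut-3-enylzinc bromide | CC(=C)CC[Zn]Br | intermediate
6 | 4-[tert-butyl(dimethyl)silyl]oxy-2-methyl-6-(3-methylbut-3-enyl)phenol | CC(=C)CCc1cc(O[Si](C)(C)C(C)(C)C)cc(C)c1O | intermediate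
7 | carbon monoxide | [C-]#[O+] | starting material
8 | methanol | CO | starting material
9 | methyl 2-[(2S)-6-[tert-butyl(dimethyl)silyl]oxy-2,8-dimethyl-3,4-dihydro-2H-chromen-2-yl]acetate | COC(=O)C[C@]1(C)CCc2cc(O[Si](C)(C)C(C)(C)C)cc(C)c2O1 | intermediate
10 | 2-[(2S)-6-[tert-butyl(dimethyl)silyl]oxy-2,8-dimethyl-3,4-dihydro-2H-chromen-2-yl]ethanol | OCC[C@]1(C)CCc2cc(O[Si](C)(C)C(C)(C)C)cc(C)c2O1 | intermediate
11 | 2-[(2S)-6-[tert-butyl(dimethyl)silyl]oxy-2,8-dimethyl-3,4-dihydro-2H-chromen-2-yl]ethyl 4-methylbenzenesulfonate | Cc1ccc(cc1)S(=O)(=O)OCC[C@]1(C)CCc2cc(O[Si](C)(C)C(C)(C)C)cc(C)c2O1 | intermediate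
12 | (R)-citronellol, (3R)-3,7-dimethyloct-6-en-1-ol | CC(C)=CCC[C@@H](C)CCO | starting material
13 | [(3R)-3,7-dimethyloct-6-enyl] 4-methylbenzenesulfonate | CC(C)=CCC[C@@H](C)CCOS(=O)(=O)c1ccc(C)cc1 | intermediate
14 | (2S)-3-bromo-2-methylpropan-1-ol | BrC[C@@H](C)CO | starting material
15 | [(2S)-3-bromo-2-methylpropoxy]-tert-butyl-dimethylsilane | BrC[C@@H](C)CO[Si](C)(C)C(C)(C)C | intermediate
16 | [(2S)-3-[tert-butyl(dimethyl)silyl]oxy-2-methylpropyl]magnesium bromide | Br[Mg]C[C@@H](C)CO[Si](C)(C)C(C)(C)C | intermediate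
17 | tert-butyl-dimethyl-[(2R,6S)-2,6,10-trimethylundec-9-enoxy]silane | CC(C)=CCC[C@@H](C)CCC[C@@H](C)CO[Si](C)(C)C(C)(C)C | intermediate
18 | (2R,6S)-2,6,10-trimethylundec-9-en-1-ol | CC(C)=CCC[C@@H](C)CCC[C@@H](C)CO | intermediate
19 | (6S,10R)-11-bromo-2,6,10-trimethylundec-2-ene | CC(C)=CCC[C@@H](C)CCC[C@@H](C)CBr | intermediate
20 | [(2R,6S)-2,6,10-trimethylundec-9-enyl]magnesium bromide | CC(C)=CCC[C@@H](C)CCC[C@@H](C)C[Mg]Br | intermediate
21 | tert-butyl-[[(2R)-2,8-dimethyl-2-[(4R,8S)-4,8,12-trimethyltridec-11-enyl]-3,4-dihydro-2H-chromen-6-yl]oxy]-dimethylsilane | CC(C)=CCC[C@@H](C)CCC[C@@H](C)CCC[C@]1(C)CCc2cc(O[Si](C)(C)C(C)(C)C)cc(C)c2O1 | intermediate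
22 | (2R)-2,8-dimethyl-2-[(4R,8S)-4,8,12-trimethyltridec-11-enyl]-3,4-dihydro-2H-chromen-6-ol | CC(C)=CCC[C@@H](C)CCC[C@@H](C)CCC[C@]1(C)CCc2cc(O)cc(C)c2O1 | target

**Step count and risks**

Total: 13 steps. Longest linear sequence: 8 steps (steps 1, 2, 3, 4, 5, 6, 12, 13, from methylhydroquinone).

Steps most likely to fail:

1. Step 4. What may go wrong: weak enantioface discrimination in the oxypalladation (this phenol has no substituent next to the alkenyl arm), or loss of turnover when zerovalent palladium aggregates before it is reoxidised. Fallback (classical resolution in place of full catalyst control): setting out from 9 of insufficient enantiomeric purity, LiOH in THF/MeOH/H2O under argon cleaves both the methyl ester and the aryl silyl ether to give 2-[(2S)-6-hydroxy-2,8-dimethyl-3,4-dihydro-2H-chromen-2-yl]acetic acid F1. Crystallisation with 1-phenylethylamine (whichever enantiomer gives the less soluble salt of the 2S acid) gives 1-phenylethylammonium 2-[(2S)-6-hydroxy-2,8-dimethyl-3,4-dihydro-2H-chromen-2-yl]acetate F2. Acidification and Fischer esterification (MeOH, cat. H2SO4) give methyl 2-[(2S)-6-hydroxy-2,8-dimethyl-3,4-dihydro-2H-chromen-2-yl]acetate F3, and TBSCl with imidazole re-silylates the phenol, coming back to the route at 9.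

2. Step 3. What may go wrong: protonolysis of the alkylzinc by the free phenol, or β-hydride elimination and chain walking at the alkylpalladium, giving reduced arene and isomerised alkenes. Fallback (carbonyl chemistry in place of the cross-coupling): setting out from 2, magnesium-mediated ortho-formylation (MgCl2, Et3N, paraformaldehyde, MeCN, reflux) gives 5-[tert-butyl(dimethyl)silyl]oxy-2-hydroxy-3-methylbenzaldehyde F4. Wittig reaction with Ph3P=CHC(O)CH3 in toluene at 80 °C gives (E)-4-[5-[tert-butyl(dimethyl)silyl]oxy-2-hydroxy-3-methylphenyl]but-3-en-2-one F5. Hydrogenation (H2, Pd/C, EtOAc) gives 4-[5-[tert-butyl(dimethyl)silyl]oxy-2-hydroxy-3-methylphenyl]butan-2-one F6. Wittig methylenation with Ph3P=CH2 (3 equiv, one of which is consumed by the phenol; THF, 0 °C → 20 °C) comes back to the route at 6.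

3. Step 12. What may go wrong: slow displacement at the tosylate, with Grignard homocoupling, reduction of the tosylate or attack at silicon competing. Fallback (sulfone alkylation and desulfonylation in place of the copper coupling): setting out from 19, PhSO2Na in DMF at 60 °C gives [(2R,6S)-2,6,10-trimethylundec-9-enyl]sulfonylbenzene F7. Setting out from 11, NaI in acetone gives tert-butyl-[[(2S)-2-(2-iodoethyl)-2,8-dimethyl-3,4-dihydro-2H-chromen-6-yl]oxy]-dimethylsilane F8. Deprotonation of F7 with n-BuLi (THF, −78 °C) and alkylation with F8 in the presence of DMPU gives the 3'-(benzenesulfonyl) derivative of 21 F9 as a mixture of epimers at C3'. Na/Hg with Na2HPO4 in MeOH/THF at −20 °C removes the sulfonyl group and comes back to the route at 21.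

**Further compounds**

F1 | step 4 | 2-[(2S)-6-hydroxy-2,8-dimethyl-3,4-dihydro-2H-chromen-2-yl]acetic acid | OC(=O)C[C@]1(C)CCc2cc(O)cc(C)c2O1
F2 | step 4 | 1-phenylethylammonium 2-[(2S)-6-hydroxy-2,8-dimethyl-3,4-dihydro-2H-chromen-2-yl]acetate (configuration of the amine not encoded in the SMILES) | CC([NH3+])c1ccccc1.[O-]C(=O)C[C@]1(C)CCc2cc(O)cc(C)c2O1
F3 | step 4 | methyl 2-[(2S)-6-hydroxy-2,8-dimethyl-3,4-dihydro-2H-chromen-2-yl]acetate | COC(=O)C[C@]1(C)CCc2cc(O)cc(C)c2O1
F4 | step 3 | 5-[tert-butyl(dimethyl)silyl]oxy-2-hydroxy-3-methylbenzaldehyde | Cc1cc(O[Si](C)(C)C(C)(C)C)cc(C=O)c1O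
F5 | step 3 | (E)-4-[5-[tert-butyl(dimethyl)silyl]oxy-2-hydroxy-3-methylphenyl]but-3-en-2-one | CC(=O)/C=C/c1cc(O[Si](C)(C)C(C)(C)C)cc(C)c1O
F6 | step 3 | 4-[5-[tert-butyl(dimethyl)silyl]oxy-2-hydroxy-3-methylphenyl]butan-2-one | CC(=O)CCc1cc(O[Si](C)(C)C(C)(C)C)cc(C)c1O
F7 | step 12 | [(2R,6S)-2,6,10-trimethylundec-9-enyl]sulfonylbenzene | CC(C)=CCC[C@@H](C)CCC[C@@H](C)CS(=O)(=O)c1ccccc1
F8 | step 12 | tert-butyl-[[(2S)-2-(2-iodoethyl)-2,8-dimethyl-3,4-dihydro-2H-chromen-6-yl]oxy]-dimethylsilane | ICC[C@]1(C)CCc2cc(O[Si](C)(C)C(C)(C)C)cc(C)c2O1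
F9 | step 12 | 3'-(benzenesulfonyl) derivative of 21, both epimers at C3', other stereocentres as in 21 | CC(C)=CCC[C@@H](C)CCC[C@@H](C)C(CC[C@]1(C)CCc2cc(O[Si](C)(C)C(C)(C)C)cc(C)c2O1)S(=O)(=O)c1ccccc1
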